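The dihydrofuran ring (O1, C2, C3, C3a, C7a) is disconnected at C3–C3a together with the ester C–O bond. The ester carbon sits on C3 beside aryl carbon C3a, the pattern produced when the carbonyl carbon of a chroman-4-one leaves the ring while the aryl carbon moves to the neighbouring carbon. A photochemical Wolff rearrangement of a 3-diazoflavanone therefore contracts the pyranone to the dihydrofuran, and the ketene is trapped by the shikimate 5-hydroxyl, which builds the ring, the ester and the cis C3 stereocentre in one operation. The precursor is a (2S)-flavanone-derived 3-diazochroman-4-one carrying the C5 tert-butyl acrylate, the C8 methoxymethyl ether and an acetonide-protected catechol ring at C2.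

Key step: step 11

Remark: the quinidine-derived thiourea in step 7 is assumed to deliver the (2S) flavanone; should the sense prove opposite, the quinine-derived pseudoenantiomer is used with no other change.

Step 1
Reactants: 1 2-bromo-3-hydroxy-4-methoxybenzaldehyde
Product: 2 2-bromo-3,4-dihydroxybenzaldehyde
Conditions: BBr3 (2.5 equiv), CH2Cl2, −78 °C → rt; then H2O
Reagents that add atoms: none
Why: Lewis acid O-demethylation of the aryl methyl ether frees the 4-hydroxyl at the outset, so that it can carry an acid-labile group instead of a methyl ether that could not be removed from the finished ester.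

Step 2
Reactants: 2 2-bromo-3,4-dihydroxybenzaldehyde
Product: 3 2-bromo-3-hydroxy-4-(methoxymethoxy)benzaldehyde
Conditions: MOMCl (1.05 equiv), K2CO3 (1.1 equiv), acetone, 0 °C → rt
Reagents that add atoms: chloromethyl methyl ether (MOMCl), COCCl
Why: Williamson-type O-alkylation under weak base should select the 4-hydroxyl, which is para to the formyl group and hence the more acidic and less hindered phenol, leaving the bromine-flanked 3-hydroxyl free to become the ring oxygen.

Step 3
Reactants: 3 2-bromo-3-hydroxy-4-(methoxymethoxy)benzaldehyde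
Product: 4 tert-butyl (E)-3-[2-bromo-3-hydroxy-4-(methoxymethoxy)phenyl]prop-2-enoate
Conditions: Ph3P=CHCO2t-Bu (1.2 equiv), toluene, 80 °C
Reagents that add atoms: tert-butyl (triphenylphosphoranylidene)acetate, CC(C)(C)OC(=O)C=P(c1ccccc1)(c1ccccc1)c1ccccc1
Why: Wittig olefination with a stabilised ylide should give the (E)-acrylate and tolerates the free phenol and the aryl bromide.

Step 4
Reactants: 4 tert-butyl (E)-3-[2-bromo-3-hydroxy-4-(methoxymethoxy)phenyl]prop-2-enoate
Product: 6 tert-butyl (E)-3-[2-acetyl-3-hydroxy-4-(methoxymethoxy)phenyl]prop-2-enoate, via enol ether 5 (not isolated)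
Conditions: Bu3SnC(OEt)=CH2 (1.5 equiv), Pd(PPh3)4 (5 mol %), toluene, 100 °C; then 1 M HCl, THF, 0 °C
Reagents that add atoms: tributyl(1-ethoxyvinyl)stannane, CCCC[Sn](CCCC)(CCCC)C(=C)OCC; water, O
Why: Stille coupling of the aryl bromide with the 1-ethoxyvinyl stannane followed by brief cold hydrolysis of the enol ether installs the methyl ketone without organolithium chemistry that the acrylate would not survive, and the short dilute-acid treatment spares the methoxymethyl ether and the tert-butyl ester.

Step 5
Reactants: 7 3,4-dihydroxybenzaldehyde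
Product: 8 2,2-dimethyl-1,3-benzodioxole-5-carbaldehyde
Conditions: Me2C(OMe)2 (excess), TsOH·H2O (cat.), toluene, reflux with distillative removal of MeOH; aqueous work-up
Reagents that add atoms: 2,2-dimethoxypropane, COC(C)(C)OC
Why: Acid-catalysed ketal exchange driven by removal of methanol closes the catechol acetonide, which is inert to the basic and photochemical steps ahead and is cleaved by the final acid.

Step 6
Reactants: 6 tert-butyl (E)-3-[2-acetyl-3-hydroxy-4-(methoxymethoxy)phenyl]prop-2-enoate; 8 2,2-dimethyl-1,3-benzodioxole-5-carbaldehyde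
Product: 9 chalcone tert-butyl (E)-3-{2-[(E)-3-(2,2-dimethyl-1,3-benzodioxol-5-yl)prop-2-enoyl]-3-hydroxy-4-(methoxymethoxy)phenyl}prop-2-enoate
Conditions: KOH (aq., excess), EtOH, 0 °C → rt; AcOH to pH 5–6, cold
Reagents that add atoms: none
Why: Claisen–Schmidt (crossed aldol) condensation with the non-enolisable aldehyde should give the (E)-chalcone, the strong base holding it as the phenoxide so that racemic ring closure is suppressed, while the tert-butyl ester resists hydroxide and the five-membered enolate Michael closure onto the neighbouring acrylate is stereoelectronically disfavoured.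

Step 7
Reactants: 9 chalcone
Product: 10 (2S)-flavanone tert-butyl (E)-3-[(2S)-2-(2,2-dimethyl-1,3-benzodioxol-5-yl)-8-(methoxymethoxy)-4-oxochroman-5-yl]prop-2-enoate
Conditions: 9-amino-9-deoxy-epi-quinidine 3,5-bis(trifluoromethyl)phenyl thiourea (10 mol %), toluene, rt; recrystallisation
Reagents that add atoms: none
Why: Asymmetric intramolecular oxa-Michael addition (6-endo-trig) under bifunctional cinchona thiourea catalysis, in which the quinuclidine activates the phenol and the thiourea binds the enone carbonyl so that one face of the β-carbon is attacked, should set C2 as (S), and the flanking ring substituent pushes the equilibrium to the closed flavanone.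

Step 8
Reactants: 10 (2S)-flavanone
Product: 12 3-diazoflavanone tert-butyl (E)-3-[(2R)-3-diazo-2-(2,2-dimethyl-1,3-benzodioxol-5-yl)-8-(methoxymethoxy)-4-oxochroman-5-yl]prop-2-enoate, via trifluoroacetyl ketone 11 (not isolated)
Conditions: LiN(SiMe3)2 (1.1 equiv), THF, −78 °C; CF3CO2CH2CF3 (1.3 equiv), −78 °C; aq. NH4Cl; then 4-AcNHC6H4SO2N3 (1.5 equiv), Et3N (1.5 equiv), H2O (1 equiv), MeCN, rt
Reagents that add atoms: 4-acetamidobenzenesulfonyl azide, CC(=O)Nc1ccc(cc1)S(=O)(=O)N=[N+]=[N-]
Why: Deacylative (Regitz-type) diazo transfer through the α-trifluoroacetyl ketone confines enolate formation to −78 °C, where β-elimination of the ring aryloxide is slow, and the transfer itself runs on the stabilised diketonate under mild amine base, so C2 keeps its spatial arrangement (the descriptor becomes R only because the diazo carbon outranks the aryl group).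

Step 9
Reactants: 13 (−)-shikimic acid
Product: 14 3,4-O-isopropylideneshikimic acid
Conditions: Me2C(OMe)2 (3 equiv), TsOH·H2O (cat.), acetone, rt; Et3N quench
Reagents that add atoms: 2,2-dimethoxypropane, COC(C)(C)OC
Why: Acetonide formation is selective for the cis-3,4-diol, which closes a cis-fused dioxolane, and leaves the trans-disposed 5-hydroxyl free.

Step 10
Reactants: 14 3,4-O-isopropylideneshikimic acid
Product: 15 tert-butyl 3,4-O-isopropylideneshikimate
Conditions: Me2NCH(Ot-Bu)2 (3 equiv), toluene, 80 °C
Reagents that add atoms: N,N-dimethylformamide di-tert-butyl acetal, CN(C)C(OC(C)(C)C)OC(C)(C)C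
Why: tert-Butyl esterification with the amide acetal alkylates only the carboxylic acid, because the reagent must be protonated by it before the tert-butyl group is transferred, so the 5-hydroxyl stays free.

Step 11
Reactants: 12 3-diazoflavanone; 15 tert-butyl 3,4-O-isopropylideneshikimate
Product: 17 fully protected target (2S,3R)-cis-dihydrobenzofuran-3-carboxylate of the shikimate 5-hydroxyl, via ketene 16 (not isolated)
Conditions: 12 (1 equiv), 15 (2.5 equiv), blue LEDs (450 nm), anhydrous toluene (0.05 M), 20 °C, Ar
Reagents that add atoms: none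
Why: Excitation of the diazo ketone, whose ring locks C=O and C=N2 s-cis, expels dinitrogen while aryl carbon C4a shifts from C4 to C3 in concert (photochemical Wolff rearrangement), so that C4 leaves the ring as the ketene carbon of 16; the closest known reaction type is the light-driven Wolff ring contraction of cyclic α-diazo ketones with capture of the ketene by an alcohol. The dihydrofuran ring (O1, C2, C3, C3a, C7a) is therefore closed by contraction of the six-membered pyranone through a 1,2-aryl shift and not by an end-to-end cyclisation, the new C3–C3a bond replacing the former C4–C4a bond. The 5-hydroxyl of 15 adds to the ketene carbonyl carbon to form the ester C–O bond and an ester enol, whose tautomerisation creates the C3 stereocentre. That centre is controlled by the C2 aryl group: the proton should reach C3 from the face opposite to it, which leaves the ester cis to the aryl ring and gives (2S,3R) under kinetic control, while C2 and the shikimate centres are untouched because no bond to them is broken. The step needs the Wolff shift to outrun carbene 1,2-hydrogen and 1,2-aryl shifts and any reaction with the acrylate units, which the locked s-cis geometry and the metal-free room-temperature photolysis should secure, and it needs the cis ester to survive, which the neutral base-free medium ensures.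

Step 12
Reactants: 17 fully protected target
Product: 18 target, (2S,3R)-4-[(E)-2-carboxyethenyl]-2-(3,4-dihydroxyphenyl)-7-hydroxy-2,3-dihydrobenzofuran-3-carboxylic acid 5-O-ester of (−)-shikimic acid
Conditions: CF3CO2H/H2O (9:1), 0 °C → rt
Reagents that add atoms: none
Why: Acidolysis in aqueous trifluoroacetic acid should remove all five protecting groups in one operation (tert-butyl esters by alkyl–oxygen cleavage, both isopropylidene ketals and the methoxymethyl acetal by hydrolysis), and the absence of base avoids C3 epimerisation, acyl migration on the shikimate diol and β-elimination of the ring oxygen, so no stereocentre is touched.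

Compound list
1 | 2-bromo-3-hydroxy-4-methoxybenzaldehyde | COc1ccc(C=O)c(Br)c1O | starting material
2 | 2-bromo-3,4-dihydroxybenzaldehyde | O=Cc1ccc(O)c(O)c1Br | intermediate
3 | 2-bromo-3-hydroxy-4-(methoxymethoxy)benzaldehyde | COCOc1ccc(C=O)c(Br)c1O | intermediate
4 | tert-butyl (E)-3-[2-bromo-3-hydroxy-4-(methoxymethoxy)phenyl]prop-2-enoate | CC(C)(C)OC(=O)/C=C/c1ccc(OCOC)c(O)c1Br | intermediate
5 | enol ether, tert-butyl (E)-3-[2-(1-ethoxyethenyl)-3-hydroxy-4-(methoxymethoxy)phenyl]prop-2-enoate (not isolated) | CCOC(=C)c1c(O)c(OCOC)ccc1/C=C/C(=O)OC(C)(C)C | intermediate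
6 | tert-butyl (E)-3-[2-acetyl-3-hydroxy-4-(methoxymethoxy)phenyl]prop-2-enoate | CC(=O)c1c(O)c(OCOC)ccc1/C=C/C(=O)OC(C)(C)C | intermediate
7 | 3,4-dihydroxybenzaldehyde | O=Cc1ccc(O)c(O)c1 | starting material
8 | 2,2-dimethyl-1,3-benzodioxole-5-carbaldehyde | CC1(C)Oc2ccc(C=O)cc2O1 | intermediate
9 | chalcone, tert-butyl (E)-3-{2-[(E)-3-(2,2-dimethyl-1,3-benzodioxol-5-yl)prop-2-enoyl]-3-hydroxy-4-(methoxymethoxy)phenyl}prop-2-enoate | CC(C)(C)OC(=O)/C=C/c1ccc(OCOC)c(O)c1C(=O)/C=C/c1ccc2OC(C)(C)Oc2c1 | intermediate
10 | (2S)-flavanone, tert-butyl (E)-3-[(2S)-2-(2,2-dimethyl-1,3-benzodioxol-5-yl)-8-(methoxymethoxy)-4-oxochroman-5-yl]prop-2-enoate | CC(C)(C)OC(=O)/C=C/c1ccc(OCOC)c2c1C(=O)C[C@@H](c1ccc3OC(C)(C)Oc3c1)O2 | intermediate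
11 | 3-trifluoroacetyl derivative of 10, C2 as in 10, C3 a labile 1,3-dicarbonyl position (not isolated) | CC(C)(C)OC(=O)/C=C/c1ccc(OCOC)c2c1C(=O)C(C(=O)C(F)(F)F)[C@@H](c1ccc3OC(C)(C)Oc3c1)O2 | intermediate
12 | 3-diazoflavanone, tert-butyl (E)-3-[(2R)-3-diazo-2-(2,2-dimethyl-1,3-benzodioxol-5-yl)-8-(methoxymethoxy)-4-oxochroman-5-yl]prop-2-enoate (C2 spatially as in 10) | CC(C)(C)OC(=O)/C=C/c1ccc(OCOC)c2c1C(=O)C(=[N+]=[N-])[C@@H](c1ccc3OC(C)(C)Oc3c1)O2 | intermediate
13 | (−)-shikimic acid, (3R,4S,5R)-3,4,5-trihydroxycyclohex-1-ene-1-carboxylic acid | O[C@@H]1CC(C(=O)O)=C[C@@H](O)[C@H]1O | starting material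
14 | 3,4-O-isopropylideneshikimic acid, (3R,4S,5R) in shikimate numbering, 5-hydroxyl free | O[C@@H]1CC(C(=O)O)=C[C@H]2OC(C)(C)O[C@H]21 | intermediate
15 | tert-butyl 3,4-O-isopropylideneshikimate, (3R,4S,5R) in shikimate numbering, 5-hydroxyl free | O[C@@H]1CC(C(=O)OC(C)(C)C)=C[C@H]2OC(C)(C)O[C@H]21 | intermediate
16 | ketene, tert-butyl (E)-3-[(2R)-2-(2,2-dimethyl-1,3-benzodioxol-5-yl)-7-(methoxymethoxy)-3-(oxomethylidene)-2,3-dihydrobenzofuran-4-yl]prop-2-enoate, C2 spatially as in 12 (not isolated) | CC(C)(C)OC(=O)/C=C/c1ccc(OCOC)c2c1C(=C=O)[C@@H](c1ccc3OC(C)(C)Oc3c1)O2 | intermediate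
17 | fully protected target, 5-O-ester of 15 with the (2S,3R)-cis-4-[(E)-2-(tert-butoxycarbonyl)ethenyl]-2-(2,2-dimethyl-1,3-benzodioxol-5-yl)-7-(methoxymethoxy)-2,3-dihydrobenzofuran-3-carboxylic acid unit | CC(C)(C)OC(=O)/C=C/c1ccc(OCOC)c2c1[C@@H](C(=O)O[C@@H]1CC(C(=O)OC(C)(C)C)=C[C@H]3OC(C)(C)O[C@H]31)[C@@H](c1ccc3OC(C)(C)Oc3c1)O2 | intermediate
18 | target, (3R,4R,5R)-5-{[(2S,3R)-4-[(E)-2-carboxyethenyl]-2-(3,4-dihydroxyphenyl)-7-hydroxy-2,3-dihydrobenzofuran-3-carbonyl]oxy}-3,4-dihydroxycyclohex-1-ene-1-carboxylic acid | O=C(O)/C=C/c1ccc(O)c2c1[C@@H](C(=O)O[C@@H]1CC(C(=O)O)=C[C@@H](O)[C@H]1O)[C@@H](c1ccc(O)c(O)c1)O2 | target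

Total step count: 12. Longest linear sequence: 9 steps (steps 1, 2, 3, 4, 6, 7, 8, 11, 12).

Steps most likely to fail

Step 11. Capture of the aryl(alkyl)ketene by the hindered secondary alcohol may be slower than its loss to traces of water or to dimerisation, and proton delivery at C3 may be less face-selective than expected. The fallback sets out from 12: the photolysis is run in THF/H2O, so that water in large excess captures the ketene and gives, by the same kinetic protonation, the cis carboxylic acid F1. F1 is then joined to 15 by carbodiimide esterification (EDC·HCl, catalytic DMAP, CH2Cl2, 0 °C, Steglich conditions, kept cold and base-poor), which comes back to the route at 17.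

Step 7. The catalyst may discriminate the two enone faces poorly, or the flavanone may re-open to the chalcone on the catalyst and lose enantiopurity. The fallback sets out from 9: NaOAc in refluxing EtOH closes the ring without stereocontrol to the racemic flavanone F2. F2 is resolved by preparative chromatography on a chiral stationary phase (amylose tris(3,5-dimethylphenylcarbamate), supercritical CO2/MeOH). The (2S) enantiomer is 10, where the route is rejoined; the (2R)-flavanone F3 is returned to 9 with KOH in EtOH and recycled.

Step 8. β-Elimination of the ring aryloxide from the lithium enolate (retro-oxa-Michael opening) may compete with C-acylation and erode the C2 configuration or return chalcone. The fallback sets out from 10: condensation with N,N-dimethylformamide dimethyl acetal (neat, 70 °C), in which no metal enolate is formed, gives the (E)-3-(dimethylaminomethylene)flavanone F4. Diazo transfer from 4-acetamidobenzenesulfonyl azide (MeCN, rt) by cycloaddition and loss of the sulfonyl formamidine then gives 12, where the route is rejoined.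

Further compounds
F1 | step 11 | (2S,3R)-cis-4-[(E)-2-(tert-butoxycarbonyl)ethenyl]-2-(2,2-dimethyl-1,3-benzodioxol-5-yl)-7-(methoxymethoxy)-2,3-dihydrobenzofuran-3-carboxylic acid | CC(C)(C)OC(=O)/C=C/c1ccc(OCOC)c2c1[C@@H](C(=O)O)[C@@H](c1ccc3OC(C)(C)Oc3c1)O2
F2 | step 7 | racemic flavanone, tert-butyl (E)-3-[2-(2,2-dimethyl-1,3-benzodioxol-5-yl)-8-(methoxymethoxy)-4-oxochroman-5-yl]prop-2-enoate | CC(C)(C)OC(=O)/C=C/c1ccc(OCOC)c2c1C(=O)CC(c1ccc3OC(C)(C)Oc3c1)O2
F3 | step 7 | (2R)-flavanone, enantiomer of 10 | CC(C)(C)OC(=O)/C=C/c1ccc(OCOC)c2c1C(=O)C[C@H](c1ccc3OC(C)(C)Oc3c1)O2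
F4 | step 8 | (E)-3-(dimethylaminomethylene) derivative of flavanone 10, C2 spatially as in 10 | CC(C)(C)OC(=O)/C=C/c1ccc(OCOC)c2c1C(=O)/C(=C/N(C)C)[C@@H](c1ccc3OC(C)(C)Oc3c1)O2
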